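**Plan**

- The target is read as (2S,4R)-luteoliflavan-(4→8)-(−)-epigallocatechin 3-O-gallate (upper flavan 2,4-trans, lower unit 2R,3R). Retrosynthesis cuts the gallate ester and the interflavan C4–C8 bond and, with the latter, takes the upper pyran ring (ring C) back to a 2-aryl-2,3-dihydrobenzofuran with an exocyclic CH2–O.
- Upper unit, forward: (2S)-eriodictyol → tribenzyl ether → 5-O-pivalate → ring contraction of ring C with a trivalent iodine reagent to the trans dihydrobenzofuran ester → diol → seven-membered cyclic sulfate tying the exocyclic CH2O to the peri oxygen (the later O5).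
- Lower unit, forward: (−)-epigallocatechin → penta-O-benzyl ether → esterification with 3,4,5-tris(benzyloxy)benzoic acid → octa-O-benzyl-(−)-epigallocatechin 3-O-gallate.
- Key event: ionisation of the sulfate, 1,2-shift of C2 (five-membered ring → six-membered ring C) to the flavan-4-yl cation, capture by C8 of the lower unit; then desulfation and hydrogenolysis.
- Enabling feature: C4 is benzylic to ring A with O1, O5 and O7 ortho/para (stabilised cation); C2 carries O1 and the electron-rich ring B (good migrating carbon); O5 sits peri to C4 (anchor for the tether).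
- Stereochemistry: upper C2 (S) from eriodictyol, carried with retention; upper C4 (R) by trans addition under control of C2; lower C2 and C3 from natural (−)-epigallocatechin.

Key step: step 8

Assumption: (2S)-eriodictyol, (−)-epigallocatechin and 3,4,5-tris(benzyloxy)benzoic acid are taken as commercial materials, the first two as enantiopure natural products.

**Route**

Step 1
Reactants: 1 (2S)-eriodictyol
Product: 2 (2S)-2-[3,4-bis(benzyloxy)phenyl]-7-(benzyloxy)-5-hydroxychroman-4-one
Conditions: BnOH (3.3 equiv), PPh3, DIAD, THF, 0 °C to rt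
Reagents that add atoms: benzyl alcohol OCc1ccccc1
Why: Mitsunobu etherification should alkylate the three acidic phenols (7-OH and the catechol) under neutral conditions, which avoids the base-induced opening of the chromanone ring that would racemise C2, while the hydrogen-bonded 5-OH stays free.

Step 2
Reactants: 2 (2S)-2-[3,4-bis(benzyloxy)phenyl]-7-(benzyloxy)-5-hydroxychroman-4-one
Product: 3 (2S)-2-[3,4-bis(benzyloxy)phenyl]-7-(benzyloxy)-4-oxochroman-5-yl pivalate
Conditions: PivCl, pyridine, DMAP (cat.), CH2Cl2, 0 °C to rt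
Reagents that add atoms: pivaloyl chloride CC(C)(C)C(Cl)=O
Why: DMAP-catalysed O-acylation should cap the chelated 5-OH as a pivalate, so that the phenol is not oxidised by the trivalent iodine reagent of the next step and can be released later by hydride.

Step 3
Reactants: 3 (2S)-2-[3,4-bis(benzyloxy)phenyl]-7-(benzyloxy)-4-oxochroman-5-yl pivalate
Product: 4 methyl (2S,3S)-2-[3,4-bis(benzyloxy)phenyl]-6-(benzyloxy)-4-(pivaloyloxy)-2,3-dihydro-1-benzofuran-3-carboxylate (2,3-trans)
Conditions: PhI(OAc)2, H2SO4 (cat.), HC(OMe)3, rt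
Reagents that add atoms: trimethyl orthoformate COC(OC)OC
Why: The oxidative ring contraction of flavanones with a trivalent iodine reagent in trimethyl orthoformate (enol ether formation, iodination at C3 anti to the 2-aryl group, 1,2-shift of ring A carbon C4a from the ketal carbon to C3, collapse of the dialkoxycarbenium ion to the methyl ester) is a known route to trans-2-aryl-2,3-dihydrobenzofuran-3-carboxylates that does not touch C2, so C2 should keep the S configuration and the new C3 centre should be set trans to the aryl group.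

Step 4
Reactants: 4 methyl (2S,3S)-2-[3,4-bis(benzyloxy)phenyl]-6-(benzyloxy)-4-(pivaloyloxy)-2,3-dihydro-1-benzofuran-3-carboxylate
Product: 5 (2S,3R)-2-[3,4-bis(benzyloxy)phenyl]-6-(benzyloxy)-3-(hydroxymethyl)-2,3-dihydro-1-benzofuran-4-ol (2,3-trans)
Conditions: LiAlH4, THF, 0 °C to rt
Reagents that add atoms: none
Why: LiAlH4 should reduce the methyl ester to the primary alcohol and cleave the aryl pivalate in the same operation (ester reduction), which unveils the peri phenol and the hydroxymethyl group without affecting either stereocentre.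

Step 5
Reactants: 5 (2S,3R)-2-[3,4-bis(benzyloxy)phenyl]-6-(benzyloxy)-3-(hydroxymethyl)-2,3-dihydro-1-benzofuran-4-ol
Product: 6 seven-membered cyclic sulfate of 5 (the peri oxygen O4 and the 3-CH2O joined through SO2; configuration as in 5)
Conditions: NaH (2.2 equiv), THF, 0 °C; then 1,1'-sulfonyldiimidazole, THF (0.01 M), −20 °C to rt; used without storage
Reagents that add atoms: 1,1'-sulfonyldiimidazole O=S(=O)(n1ccnc1)n1ccnc1
Why: Double O-sulfonylation of a bis-alkoxide with 1,1'-sulfonyldiimidazole is an established, oxidant-free way to cyclic sulfates, and high dilution should favour closure of the seven-membered ring between the peri phenoxide and the primary alkoxide.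

Step 6
Reactants: 7 (−)-epigallocatechin
Product: 8 (2R,3R)-5,7-bis(benzyloxy)-2-[3,4,5-tris(benzyloxy)phenyl]chroman-3-ol (penta-O-benzyl-(−)-epigallocatechin)
Conditions: BnBr (5.5 equiv), K2CO3, DMF (degassed), argon, 0 °C to rt
Reagents that add atoms: benzyl bromide BrCc1ccccc1
Why: Williamson etherification with K2CO3 should alkylate the five phenols and leave the much less acidic secondary 3-OH free, while low temperature and exclusion of oxygen guard the pyrogallol ring against oxidation and C2 against base-induced epimerisation.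

Step 7
Reactants: 8 penta-O-benzyl-(−)-epigallocatechin; 9 3,4,5-tris(benzyloxy)benzoic acid
Product: 10 octa-O-benzyl-(−)-epigallocatechin 3-O-gallate
Conditions: DCC, DMAP (cat.), CH2Cl2, 0 °C to rt
Reagents that add atoms: none
Why: Steglich esterification should acylate the axial secondary 3-OH through the acylpyridinium ion without touching C2 or C3, and it leaves ring A as a 5,7-dibenzyloxy nucleophile that reacts at C8.

Step 8
Reactants: 6 seven-membered cyclic sulfate of 5; 10 octa-O-benzyl-(−)-epigallocatechin 3-O-gallate (3 equiv)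
Product: 13 (2S,4R)-3',4',7-tri-O-benzylluteoliflavan-(4→8)-octa-O-benzyl-(−)-epigallocatechin 3-O-gallate (upper 5-OH free), via flavan-4-yl cation sulfate zwitterion 11 (not isolated), via aryl hydrogen sulfate 12 (not isolated)
Conditions: (CF3)2CHOH/CH2Cl2 1:2, 0 °C to rt; then THF/H2O 10:1, TsOH·H2O (cat.), 40 °C; NaHCO3 work-up
Reagents that add atoms: none
Why: Proposed new method: ionisation of the primary C–O bond of the cyclic sulfate in hexafluoroisopropanol should be assisted by the anti-periplanar C2–C3 bond of the dihydrofuran ring, so that C2 (benzylic to ring B and bearing O1) shifts from C3 to the exocyclic carbon with retention and the five-membered ring expands to the six-membered pyran ring as the 5,7-dioxygenated flavan-4-yl cation (or its covalent six-membered 4,5-cyclic sulfate), which is then captured by C8 of 10 in a Friedel–Crafts alkylation. The closest known reaction types are the Wagner–Meerwein ring expansion of cycloalkylcarbinyl sulfonates and dyotropic ring expansions for the first event, and the Lewis-acid coupling of 4-oxygenated flavans with 5,7-di-O-benzylflavan-3-ols for the second. The pyran ring is closed by ring expansion through a 1,2-carbon shift (equivalent to a 6-endo Prins closure if the shift is stepwise), and no other ring is formed. C2 should keep the S configuration of eriodictyol because it migrates with retention, and the new C4 centre is controlled by C2: the nucleophile adds quasi-axially to the half-chair cation on the face anti to the equatorial ring B, which gives the 2,4-trans (4R) product. The step needs migration of C2 in preference to a hydride shift or phenonium participation by ring A, which the seven-membered tether secures by holding the leaving oxygen anti to C2–C3 and gauche to C3–H and C3–C3a, and it needs attack at C8 and not C6 of 10, which is favoured because C6 is flanked by two benzyloxy groups. The aryl hydrogen sulfate left on O5 is cleaved by acid-catalysed solvolysis in wet THF in the same flask.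

Step 9
Reactants: 13 (2S,4R)-3',4',7-tri-O-benzylluteoliflavan-(4→8)-octa-O-benzyl-(−)-epigallocatechin 3-O-gallate (upper 5-OH free)
Product: 14 (2S,4R)-luteoliflavan-(4→8)-(−)-epigallocatechin 3-O-gallate (target)
Conditions: H2 (1 atm), Pd(OH)2/C, THF/MeOH/H2O, rt
Reagents that add atoms: none
Why: Hydrogenolysis over Pd(OH)2/C should remove all eleven benzyl ethers under neutral conditions that are standard for benzylated proanthocyanidin gallates and leave the gallate ester, the interflavan bond and the four stereocentres intact.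

**Compound list**

1 | (2S)-eriodictyol, (2S)-2-(3,4-dihydroxyphenyl)-5,7-dihydroxychroman-4-one | O=C1C[C@@H](c2ccc(O)c(O)c2)Oc2cc(O)cc(O)c21 | starting material
2 | (2S)-2-[3,4-bis(benzyloxy)phenyl]-7-(benzyloxy)-5-hydroxychroman-4-one | O=C1C[C@@H](c2ccc(OCc3ccccc3)c(OCc3ccccc3)c2)Oc2cc(OCc3ccccc3)cc(O)c21 | intermediate
3 | (2S)-2-[3,4-bis(benzyloxy)phenyl]-7-(benzyloxy)-4-oxochroman-5-yl pivalate | O=C1C[C@@H](c2ccc(OCc3ccccc3)c(OCc3ccccc3)c2)Oc2cc(OCc3ccccc3)cc(OC(=O)C(C)(C)C)c21 | intermediate
4 | methyl (2S,3S)-2-[3,4-bis(benzyloxy)phenyl]-6-(benzyloxy)-4-(pivaloyloxy)-2,3-dihydro-1-benzofuran-3-carboxylate (2,3-trans) | COC(=O)[C@@H]1[C@@H](c2ccc(OCc3ccccc3)c(OCc3ccccc3)c2)Oc2cc(OCc3ccccc3)cc(OC(=O)C(C)(C)C)c21 | intermediate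
5 | (2S,3R)-2-[3,4-bis(benzyloxy)phenyl]-6-(benzyloxy)-3-(hydroxymethyl)-2,3-dihydro-1-benzofuran-4-ol (2,3-trans) | OC[C@@H]1[C@@H](c2ccc(OCc3ccccc3)c(OCc3ccccc3)c2)Oc2cc(OCc3ccccc3)cc(O)c21 | intermediate
6 | seven-membered cyclic sulfate of 5 (O4 of the benzofuran joined to the 3-CH2O through SO2; 2,3-trans) | O=S1(=O)OC[C@@H]2[C@@H](c3ccc(OCc4ccccc4)c(OCc4ccccc4)c3)Oc3cc(OCc4ccccc4)cc(O1)c32 | intermediate
7 | (−)-epigallocatechin, (2R,3R)-2-(3,4,5-trihydroxyphenyl)chromane-3,5,7-triol | O[C@@H]1Cc2c(O)cc(O)cc2O[C@@H]1c1cc(O)c(O)c(O)c1 | starting material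
8 | (2R,3R)-5,7-bis(benzyloxy)-2-[3,4,5-tris(benzyloxy)phenyl]chroman-3-ol (penta-O-benzyl-(−)-epigallocatechin) | O[C@@H]1Cc2c(OCc3ccccc3)cc(OCc3ccccc3)cc2O[C@@H]1c1cc(OCc2ccccc2)c(OCc2ccccc2)c(OCc2ccccc2)c1 | intermediate
9 | 3,4,5-tris(benzyloxy)benzoic acid | O=C(O)c1cc(OCc2ccccc2)c(OCc2ccccc2)c(OCc2ccccc2)c1 | starting material
10 | octa-O-benzyl-(−)-epigallocatechin 3-O-gallate | O=C(O[C@@H]1Cc2c(OCc3ccccc3)cc(OCc3ccccc3)cc2O[C@@H]1c1cc(OCc2ccccc2)c(OCc2ccccc2)c(OCc2ccccc2)c1)c1cc(OCc2ccccc2)c(OCc2ccccc2)c(OCc2ccccc2)c1 | intermediate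
11 | (2S)-2-[3,4-bis(benzyloxy)phenyl]-7-(benzyloxy)chroman-4-ylium-5-yl sulfate, zwitterion (ring-expanded flavan-4-yl cation) | [O-]S(=O)(=O)Oc1cc(OCc2ccccc2)cc2O[C@H](c3ccc(OCc4ccccc4)c(OCc4ccccc4)c3)C[CH+]c12 | intermediate
12 | 5-O-sulfate (aryl hydrogen sulfate) of 13, 2,4-trans | O=C(O[C@@H]1Cc2c(OCc3ccccc3)cc(OCc3ccccc3)c([C@@H]3C[C@@H](c4ccc(OCc5ccccc5)c(OCc5ccccc5)c4)Oc4cc(OCc5ccccc5)cc(OS(=O)(=O)O)c43)c2O[C@@H]1c1cc(OCc2ccccc2)c(OCc2ccccc2)c(OCc2ccccc2)c1)c1cc(OCc2ccccc2)c(OCc2ccccc2)c(OCc2ccccc2)c1 | intermediate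
13 | (2S,4R)-3',4',7-tri-O-benzylluteoliflavan-(4→8)-octa-O-benzyl-(−)-epigallocatechin 3-O-gallate, upper 5-OH free, 2,4-trans | O=C(O[C@@H]1Cc2c(OCc3ccccc3)cc(OCc3ccccc3)c([C@@H]3C[C@@H](c4ccc(OCc5ccccc5)c(OCc5ccccc5)c4)Oc4cc(OCc5ccccc5)cc(O)c43)c2O[C@@H]1c1cc(OCc2ccccc2)c(OCc2ccccc2)c(OCc2ccccc2)c1)c1cc(OCc2ccccc2)c(OCc2ccccc2)c(OCc2ccccc2)c1 | intermediate
14 | (2S,4R)-luteoliflavan-(4→8)-(−)-epigallocatechin 3-O-gallate | O=C(O[C@@H]1Cc2c(O)cc(O)c([C@@H]3C[C@@H](c4ccc(O)c(O)c4)Oc4cc(O)cc(O)c43)c2O[C@@H]1c1cc(O)c(O)c(O)c1)c1cc(O)c(O)c(O)c1 | target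

**Count**

Total steps: 9. Longest linear sequence: 7 steps (steps 1, 2, 3, 4, 5, 8, 9); steps 6 and 7 form a two-step side branch that joins at step 8.

**Steps most likely to fail, with fallbacks**

1. Step 8 (proposed new method). The shift may not be selective: a hydride shift followed by elimination would drain material to a 3-methylbenzofuran. A stepwise fragmentation and Prins reclosure could erode the configuration at C2. The facial selectivity at C4 may be modest, and the nucleophile could react partly at C6. Fallback by known chemistry, setting out from compound 2: reduction of the chelated ketone with NaBH4 in MeOH/THF at 0 °C should give the 2,4-cis flavan-4-ol, (2S,4S)-2-[3,4-bis(benzyloxy)phenyl]-7-(benzyloxy)chromane-4,5-diol F1. Ionisation of its benzylic hydroxyl with Me3SiOTf (cat.) in CH2Cl2 at −78 °C in the presence of 10 (3 equiv) is the established flavan-4-ol/flavan-3-ol coupling and should give the 2,4-trans product. The fallback comes back to the route at compound 13.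

2. Step 3. The trivalent iodine reagent may instead induce a 2,3-shift of ring B (isoflavone), dehydrogenation to the flavone, or oxidation of the electron-rich rings, and acid may partly open the chromanone and racemise C2. Fallback setting out from compound 3: C-acylation of the lithium enolate (LiN(SiMe3)2, CF3CO2CH2CF3, THF, −78 °C) should give the activated diketone, (2S)-2-[3,4-bis(benzyloxy)phenyl]-7-(benzyloxy)-4-oxo-3-(trifluoroacetyl)chroman-5-yl pivalate F2. Detrifluoroacetylative diazo transfer with MsN3 and Et3N in MeCN then gives the diazo ketone, (2R)-2-[3,4-bis(benzyloxy)phenyl]-7-(benzyloxy)-3-diazo-4-oxochroman-5-yl pivalate F3 (same spatial arrangement at C2 as in 3). Photochemical Wolff rearrangement in MeOH contracts the ring through a ketene that methanol traps. Protonation anti to the aryl group should give mainly the cis ester, methyl (2S,3R)-2-[3,4-bis(benzyloxy)phenyl]-6-(benzyloxy)-4-(pivaloyloxy)-2,3-dihydro-1-benzofuran-3-carboxylate F4. Equilibration at C3 with DBU in toluene to the trans isomer comes back to the route at compound 4.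

3. Step 5. Intermolecular sulfonylation (oligomers) may outrun closure of the seven-membered ring, and imidazolide may open the product at the primary carbon. Fallback setting out from compound 5, in two chemoselective stages: SO2F2 and Et3N in CH2Cl2 should fluorosulfonylate only the phenol to give the aryl fluorosulfate, (2S,3R)-2-[3,4-bis(benzyloxy)phenyl]-6-(benzyloxy)-3-(hydroxymethyl)-2,3-dihydro-1-benzofuran-4-yl sulfurofluoridate F5. DBU in MeCN at high dilution then closes the ring by intramolecular sulfur–fluoride exchange, with no nucleophilic counter-ion left in the flask. The fallback comes back to the route at compound 6.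

**Further compounds**

F1 | step 8 | (2S,4S)-2-[3,4-bis(benzyloxy)phenyl]-7-(benzyloxy)chromane-4,5-diol (2,4-cis) | O[C@H]1C[C@@H](c2ccc(OCc3ccccc3)c(OCc3ccccc3)c2)Oc2cc(OCc3ccccc3)cc(O)c21
F2 | step 3 | (2S)-2-[3,4-bis(benzyloxy)phenyl]-7-(benzyloxy)-4-oxo-3-(trifluoroacetyl)chroman-5-yl pivalate (C3 epimers and enol) | O=C(C1C(=O)c2c(OC(=O)C(C)(C)C)cc(OCc3ccccc3)cc2O[C@@H]1c1ccc(OCc2ccccc2)c(OCc2ccccc2)c1)C(F)(F)F
F3 | step 3 | (2R)-2-[3,4-bis(benzyloxy)phenyl]-7-(benzyloxy)-3-diazo-4-oxochroman-5-yl pivalate | [N-]=[N+]=C1C(=O)c2c(OC(=O)C(C)(C)C)cc(OCc3ccccc3)cc2O[C@@H]1c1ccc(OCc2ccccc2)c(OCc2ccccc2)c1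
F4 | step 3 | methyl (2S,3R)-2-[3,4-bis(benzyloxy)phenyl]-6-(benzyloxy)-4-(pivaloyloxy)-2,3-dihydro-1-benzofuran-3-carboxylate (2,3-cis) | COC(=O)[C@H]1[C@@H](c2ccc(OCc3ccccc3)c(OCc3ccccc3)c2)Oc2cc(OCc3ccccc3)cc(OC(=O)C(C)(C)C)c21
F5 | step 5 | (2S,3R)-2-[3,4-bis(benzyloxy)phenyl]-6-(benzyloxy)-3-(hydroxymethyl)-2,3-dihydro-1-benzofuran-4-yl sulfurofluoridate | OC[C@@H]1[C@@H](c2ccc(OCc3ccccc3)c(OCc3ccccc3)c2)Oc2cc(OCc3ccccc3)cc(OS(=O)(=O)F)c21
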